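## Retrosynthetic overview

1. Target 15 is the ring-closed (hemiketal) form of a δ-hydroxy α-bromo methyl ketone. Its (E)-bromovinyl group goes back to an aldehyde (Takai), which leaves a 1,6-keto aldehyde (ketone = C2, aldehyde = C3').
2. Enabling feature: on the oxane ring (O1, C2–C6) the hemiketal OH at C2 and the C5 side chain are cis. C2 and side-chain carbon C3' can therefore be reconnected as a 1,2-diol. This closes a cyclohexane (C2–C3–C4–C5–C2'–C3') across the oxane ring and turns the segment C5–C6–O1–C2 into the O–C(=O) bridge of a 2-oxabicyclo[2.2.2]octane.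
3. That bicycle is the [4+2] adduct of 4,6-dimethyl-2-pyrone with a CH2=CBr unit, used as 2-bromoacrolein (formyl = removable activator). The pyrone methyls become C2–CH3 and C2'–CH3, and its ring O and C=O become O1 and C6. The cycloaddition makes C4–C5 and C3–C2 and fixes C5.
4. Inside the rigid bicycle the formyl carbon is excised (sets C3–H). The C2'=C3' alkene is taken to the ketone and chlorinated on the lactone-side face (sets C2'). Reduction, glycol cleavage and olefination follow.
5. Ring order: cyclohexene and lactone (future oxane) rings form together in step 1. The lactone is opened in step 6 and the carbocycle is cleaved in step 8. The oxane ring closes again as the hemiketal in step 9.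

Key step: step 1

Locants: target = oxane numbering O1, C2–C6, with side chain C1' (CH3), C2' (C–Cl), C3', C4' (CHBr). Bicycles = 2-oxabicyclo[2.2.2]octane numbering, where C1 = later C2, C3 = later C6, C4 = later C5, C5 = later C2', C6 = later C3', C7 = later C3, C8 = later C4. "Endo" means syn to the C5–C6 bridge and "exo" means syn to the O2–C3 bridge.

Assumption: the absolute sense of induction in step 1 is taken from the accepted formyl C–H···O binding model for 2-substituted acroleins on this catalyst family. Should the adduct prove antipodal, the (S)-configured catalyst is used and nothing else changes.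

Assumption: 2-bromoacrolein is treated as a purchasable fine chemical.

## Route

Step 1
Reactants: 1 4,6-dimethyl-2H-pyran-2-one; 2 2-bromoprop-2-enal (2-bromoacrolein)
Product: 3 (1S,4S,7S)-7-bromo-1,5-dimethyl-3-oxo-2-oxabicyclo[2.2.2]oct-5-ene-7-carbaldehyde (Br endo; CHO exo)
Conditions: (R)-3,3-diphenyl-1-(2-methylphenyl)tetrahydro-1H,3H-pyrrolo[1,2-c][1,3,2]oxazaborole (20 mol %), HN(SO2CF3)2 (20 mol %), CH2Cl2, −78 → −20 °C
Reagents that add atoms: none
Why: Proposed new method: the protonated oxazaborolidine binds the formyl oxygen of 2, and the nucleophilic pyrone carbon C3 attacks the CH2 terminus while pyrone C6 closes on the C–Br carbon in a concerted but strongly asynchronous normal-electron-demand Diels–Alder reaction; the closest known reaction types are the oxazaborolidinium-catalysed enantioselective Diels–Alder reactions of 2-bromoacrolein with simple dienes and the thermal or high-pressure Diels–Alder reactions of 2-pyrones with acrylic dienophiles that keep the CO2 bridge, but the union of a chiral boron Lewis acid, an enal and a simple alkyl-2-pyrone is without precedent. Both new rings, the cyclohexene (C1–C7–C8–C4–C5–C6) and the bridged δ-lactone that is the future oxane ring (C1–O2–C3–C4–C8–C7), close at once by suprafacial [4π+2π] addition across pyrone C3 and C6. The bridgeheads C1 and C4 are locked cis by the O–C(=O) tether and their absolute sense is fixed by the catalyst, whose aryl group shields one face of the bound enal, while C7 follows from the formyl-exo/bromine-endo orientation typical of 2-substituted acroleins. The regiochemistry needed (C–Br carbon to the oxygen-bearing pyrone C6) is secured by the ring oxygen and by the methyl groups at pyrone C4 and C6, which all raise the HOMO coefficient at C3 and stabilise the positive charge that develops at C4/C6 (ortho/para rule). A single exo/endo mode is also needed, because the two modes give antipodal bridgeheads from the same enal face. The low temperature keeps the adduct from losing CO2 and disfavours rearomatising conjugate alkylation at pyrone C3.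

Step 2
Reactants: 3 (1S,4S,7S)-7-bromo-1,5-dimethyl-3-oxo-2-oxabicyclo[2.2.2]oct-5-ene-7-carbaldehyde
Product: 4 (1S,4S,7S)-7-bromo-1,5-dimethyl-3-oxo-2-oxabicyclo[2.2.2]oct-5-ene-7-carboxylic acid
Conditions: NaClO2, NaH2PO4, 2-methylbut-2-ene, t-BuOH/H2O, 0 °C
Reagents that add atoms: sodium chlorite, [Na+].[O-]Cl=O
Why: The Pinnick oxidation turns the non-enolisable α-bromo aldehyde into the acid under near-neutral conditions that leave the lactone, the tertiary bromide and (thanks to the HOCl scavenger) the trisubstituted alkene alone, and no stereocentre is touched.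

Step 3
Reactants: 4 (1S,4S,7S)-7-bromo-1,5-dimethyl-3-oxo-2-oxabicyclo[2.2.2]oct-5-ene-7-carboxylic acid
Product: 7 (1S,4S,7S)-7-bromo-1,5-dimethyl-2-oxabicyclo[2.2.2]oct-5-en-3-one (Br endo), via acid chloride 5 (not isolated), via thiohydroxamate ester 6 (not isolated)
Conditions: (COCl)2, N,N-dimethylformamide (cat.), CH2Cl2, 0 °C → rt, evaporate; sodium 2-thioxopyridin-1(2H)-olate, 4-(dimethylamino)pyridine (cat.), CH2Cl2, 0 °C, dark; then t-BuSH (large excess), hv (tungsten lamp), 0 °C
Reagents that add atoms: none
Why: In this Barton reductive decarboxylation, homolysis of 6 and loss of CO2 give the α-bromo radical at C7, which should take hydrogen from the bulky thiol on its exo face (flanked only by the substituent-free ring oxygen O2) rather than on the endo face next to C6–H, so that bromine ends endo (7S) and anti to the C1–O2 bond, while the excess of thiol outruns homoallyl rearrangement.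

Step 4
Reactants: 7 (1S,4S,7S)-7-bromo-1,5-dimethyl-2-oxabicyclo[2.2.2]oct-5-en-3-one
Product: 9 (1S,4S,5R,7S)-7-bromo-1,5-dimethyl-2-oxabicyclo[2.2.2]octane-3,6-dione, via C6-alkylborane 8 (not isolated)
Conditions: BH3·SMe2, THF, 0 °C → rt; then N-methylmorpholine N-oxide, [nPr4N][RuO4] (5 mol %), 4 Å molecular sieves, CH2Cl2, rt
Reagents that add atoms: N-methylmorpholine N-oxide, C[N+]1([O-])CCOCC1
Why: Hydroboration puts boron on the less substituted alkene carbon C6 from the face syn to the lactone bridge (the other face lies under the endo bromine, and β-elimination of the C1 acyloxy group is barred at a bridgehead), and the one-pot N-oxide/perruthenate oxidation of the alkylborane gives the ketone directly, the C5 configuration (5R from syn addition) being of no consequence because step 5 erases it.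

Step 5
Reactants: 9 (1S,4S,5R,7S)-7-bromo-1,5-dimethyl-2-oxabicyclo[2.2.2]octane-3,6-dione
Product: 10 (1S,4R,5S,7S)-7-bromo-5-chloro-1,5-dimethyl-2-oxabicyclo[2.2.2]octane-3,6-dione
Conditions: SO2Cl2, CH2Cl2, 0 °C → rt, dark
Reagents that add atoms: sulfuryl chloride, O=S(=O)(Cl)Cl
Why: Electrophilic α-chlorination of the ketone runs through its only possible enol (C5=C6, since C1 is quaternary), and chlorine should enter on the enol face syn to the lactone bridge, whose O and C=O carry no inward substituent, because the other face is screened by the endo hydrogen at C8 and the endo bromine at C7, which sets the tertiary chloride (5S).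

Step 6
Reactants: 10 (1S,4R,5S,7S)-7-bromo-5-chloro-1,5-dimethyl-2-oxabicyclo[2.2.2]octane-3,6-dione
Product: 11 (1S,2S,3S,4R,6S)-6-bromo-3-chloro-4-(hydroxymethyl)-1,3-dimethylcyclohexane-1,2-diol
Conditions: LiBH4, THF, 0 °C; aqueous work-up
Reagents that add atoms: none
Why: Borohydride reduction opens the strained bridged δ-lactone to the primary/tertiary diol and reduces the α-chloro ketone to the carbinol (hydride expected from the less screened lactone-side face, 2S, a centre destroyed in step 8), the alkyl halides being inert to the reagent and the boron-bound halohydrin oxygens too weakly nucleophilic at 0 °C to close epoxides.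

Step 7
Reactants: 11 (1S,2S,3S,4R,6S)-6-bromo-3-chloro-4-(hydroxymethyl)-1,3-dimethylcyclohexane-1,2-diol
Product: 12 (1S,2S,3S,4R,6S)-6-bromo-3-chloro-1,3-dimethyl-4-{[(triethylsilyl)oxy]methyl}cyclohexane-1,2-diol
Conditions: Et3SiCl (1.05 equiv), imidazole, CH2Cl2, −20 °C
Reagents that add atoms: chlorotriethylsilane, CC[Si](Cl)(CC)CC
Why: Selective silylation takes the primary alcohol in preference to the hindered secondary and tertiary ones, which keeps this oxygen from trapping the aldehyde of 13 as a five-membered lactol, and no stereocentre is touched.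

Step 8
Reactants: 12 (1S,2S,3S,4R,6S)-6-bromo-3-chloro-1,3-dimethyl-4-{[(triethylsilyl)oxy]methyl}cyclohexane-1,2-diol
Product: 13 (2S,3R,5S)-5-bromo-2-chloro-2-methyl-6-oxo-3-{[(triethylsilyl)oxy]methyl}heptanal
Conditions: Pb(OAc)4, CH2Cl2, 0 °C
Reagents that add atoms: none
Why: The Criegee glycol cleavage cuts the C1–C2 bond of the tertiary/secondary trans-diol (reachable through the diequatorial chair or the acyclic pathway open to this reagent) and unveils the methyl ketone and the non-enolisable α-chloro aldehyde under non-basic conditions, so the α-bromo centre is not epimerised and no new stereocentre arises.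

Step 9
Reactants: 13 (2S,3R,5S)-5-bromo-2-chloro-2-methyl-6-oxo-3-{[(triethylsilyl)oxy]methyl}heptanal
Product: 15 (2R,3S,5R)-3-bromo-5-[(2S,3E)-4-bromo-2-chlorobut-3-en-2-yl]-2-methyloxan-2-ol, via silyl ether 14 (not isolated)
Conditions: CrBr2 (6 equiv) and CHBr3 (1.5 equiv) aged in THF, 0 °C, 30 min; then 13, 0 °C; filtration through silica; then HF·pyridine, pyridine, THF, 0 °C
Reagents that add atoms: bromoform, BrC(Br)Br
Why: In the Takai olefination the geminal dichromium carbenoid adds only to the aldehyde and eliminates to the (E)-bromoalkene (bulky quaternary substituent and bromine anti), ageing the reagent at the 4:1 ratio consumes free divalent chromium before the α-bromo ketone is exposed, and fluoride desilylation frees the C6 hydroxyl, which adds to the ketone so that the hemiketal centre settles under thermodynamic control as 2R (OH axial by the anomeric effect; CH3, Br and side chain equatorial).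

## Compound list

| No. | Name | SMILES | Role |
|---|---|---|---|
| 1 | 4,6-dimethyl-2H-pyran-2-one | CC1=CC(C)=CC(=O)O1 | starting material |
| 2 | 2-bromoprop-2-enal | C=C(Br)C=O | starting material |
| 3 | (1S,4S,7S)-7-bromo-1,5-dimethyl-3-oxo-2-oxabicyclo[2.2.2]oct-5-ene-7-carbaldehyde (Br endo, CHO exo) | C[C@]12OC(=O)[C@H](C(C)=C1)C[C@@]2(Br)C=O | intermediate |
| 4 | (1S,4S,7S)-7-bromo-1,5-dimethyl-3-oxo-2-oxabicyclo[2.2.2]oct-5-ene-7-carboxylic acid | C[C@]12OC(=O)[C@H](C(C)=C1)C[C@@]2(Br)C(=O)O | intermediate |
| 5 | (1S,4S,7S)-7-bromo-1,5-dimethyl-3-oxo-2-oxabicyclo[2.2.2]oct-5-ene-7-carbonyl chloride | C[C@]12OC(=O)[C@H](C(C)=C1)C[C@@]2(Br)C(=O)Cl | intermediate |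
| 6 | 2-thioxopyridin-1(2H)-yl ester of acid 4 (Barton ester) | C[C@]12OC(=O)[C@H](C(C)=C1)C[C@@]2(Br)C(=O)On1ccccc1=S | intermediate |
| 7 | (1S,4S,7S)-7-bromo-1,5-dimethyl-2-oxabicyclo[2.2.2]oct-5-en-3-one (Br endo) | C[C@]12OC(=O)[C@H](C(C)=C1)C[C@@H]2Br | intermediate |
| 8 | (1S,4S,5S,6S,7S)-6-boranyl-7-bromo-1,5-dimethyl-2-oxabicyclo[2.2.2]octan-3-one (H and BH2 added syn to the lactone bridge) | C[C@]12OC(=O)[C@H]([C@@H](C)[C@@H]1B)C[C@@H]2Br | intermediate |
| 9 | (1S,4S,5R,7S)-7-bromo-1,5-dimethyl-2-oxabicyclo[2.2.2]octane-3,6-dione | C[C@]12OC(=O)[C@H]([C@@H](C)C1=O)C[C@@H]2Br | intermediate |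
| 10 | (1S,4R,5S,7S)-7-bromo-5-chloro-1,5-dimethyl-2-oxabicyclo[2.2.2]octane-3,6-dione (Cl syn to the lactone bridge) | C[C@]12OC(=O)[C@H]([C@](C)(Cl)C1=O)C[C@@H]2Br | intermediate |
| 11 | (1S,2S,3S,4R,6S)-6-bromo-3-chloro-4-(hydroxymethyl)-1,3-dimethylcyclohexane-1,2-diol | C[C@@]1(O)[C@@H](Br)C[C@H](CO)[C@](C)(Cl)[C@H]1O | intermediate |
| 12 | (1S,2S,3S,4R,6S)-6-bromo-3-chloro-1,3-dimethyl-4-{[(triethylsilyl)oxy]methyl}cyclohexane-1,2-diol | C[C@@]1(O)[C@@H](Br)C[C@H](CO[Si](CC)(CC)CC)[C@](C)(Cl)[C@H]1O | intermediate |
| 13 | (2S,3R,5S)-5-bromo-2-chloro-2-methyl-6-oxo-3-{[(triethylsilyl)oxy]methyl}heptanal | CC(=O)[C@@H](Br)C[C@H](CO[Si](CC)(CC)CC)[C@](C)(Cl)C=O | intermediate |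
| 14 | (3S,5R,6S,7E)-3,8-dibromo-6-chloro-6-methyl-5-{[(triethylsilyl)oxy]methyl}oct-7-en-2-one | CC(=O)[C@@H](Br)C[C@H](CO[Si](CC)(CC)CC)[C@](C)(Cl)/C=C/Br | intermediate |
| 15 | (2R,3S,5R)-3-bromo-5-[(2S,3E)-4-bromo-2-chlorobut-3-en-2-yl]-2-methyloxan-2-ol | C[C@@](Cl)(/C=C/Br)[C@H]1CO[C@@](C)(O)[C@@H](Br)C1 | target |

Total step count: 9
Longest linear sequence: 9 steps (from 1 or 2 to 15)

## Steps most likely to fail

**Step 1 (proposed new method).**
- Risks: the Lewis-basic pyrone carbonyl may sequester the boron cation. The polar pathway may leak into rearomatising conjugate alkylation at pyrone C3. Compound 2 may polymerise. Weak exo/endo discrimination may erode the enantiomeric purity.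
- Fallback (known chemistry; sets out from 1 and 2, comes back at 4): the uncatalysed cycloaddition is run under high pressure (about 13 kbar, CH2Cl2, 30 °C, trace of hydroquinone), the established way to keep the CO2 bridge in pyrone adducts, to give the racemic aldehyde F1. Pinnick oxidation gives the racemic acid F2. Classical resolution by fractional crystallisation of the 1-phenylethylammonium salt F3 (amine enantiomer chosen for crystallising the (1S,4S,7S) acid), followed by acidification with dilute HCl, delivers 4.

**Step 9.**
- Risks: residual divalent chromium may reduce the α-bromo ketone to a chromium enolate. The bromide-rich trivalent chromium may exchange or ionise the tertiary chloride, which becomes allylic after olefination.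
- Fallback (sets out from 13, comes back at 14): the ketone is masked at the alcohol level. NaBH4 in MeOH at −20 °C reduces both carbonyl groups to the diol F4. 2,2,6,6-Tetramethylpiperidin-1-oxyl (cat.) with PhI(OAc)2 oxidises only the primary alcohol, giving the hydroxy aldehyde F5, whose bromide is now a plain secondary alkyl bromide inert to divalent chromium. Takai olefination under standard conditions gives the bromohydrin F6. Dess–Martin periodinane restores the ketone without touching C3 and gives 14, which is desilylated as in step 9.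

**Step 3.**
- Risks: poor facial selectivity in the hydrogen transfer to the planar α-bromo radical, or homoallyl/cyclopropylcarbinyl rearrangement of that radical.
- Fallback (sets out from 7 as obtained, mixed with the exo bromide F7, and comes back at 7): a stereoconvergent opening and re-closure. Zn dust in AcOH/THF (Boord-type reductive 1,2-elimination of bromide and carboxylate) converts both epimers into the dienoic acid F8, which keeps only the stereocentre set in step 1. Bromolactonisation (NBS, NaHCO3, MeCN, 0 °C) closes the lactone again. The tethered carboxylate can reach the methyl-bearing diene terminus only from its own face and bromine enters anti to it, so 7 alone should result.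

## Further compounds

F1 | step 1 | racemic 7-bromo-1,5-dimethyl-3-oxo-2-oxabicyclo[2.2.2]oct-5-ene-7-carbaldehyde (3 plus its enantiomer) | C[C@]12OC(=O)[C@H](C(C)=C1)C[C@@]2(Br)C=O.C[C@@]12OC(=O)[C@@H](C(C)=C1)C[C@]2(Br)C=O
F2 | step 1 | racemic 7-bromo-1,5-dimethyl-3-oxo-2-oxabicyclo[2.2.2]oct-5-ene-7-carboxylic acid (4 plus its enantiomer) | C[C@]12OC(=O)[C@H](C(C)=C1)C[C@@]2(Br)C(=O)O.C[C@@]12OC(=O)[C@@H](C(C)=C1)C[C@]2(Br)C(=O)O
F3 | step 1 | 1-phenylethylammonium salt of 4 (the structure does not show the hand of the amine) | C[C@]12OC(=O)[C@H](C(C)=C1)C[C@@]2(Br)C(=O)O.CC(N)c1ccccc1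
F4 | step 9 | (2S,3R,5S)-5-bromo-2-chloro-2-methyl-3-{[(triethylsilyl)oxy]methyl}heptane-1,6-diol (C6 epimers) | CC(O)[C@@H](Br)C[C@H](CO[Si](CC)(CC)CC)[C@](C)(Cl)CO
F5 | step 9 | (2S,3R,5S)-5-bromo-2-chloro-6-hydroxy-2-methyl-3-{[(triethylsilyl)oxy]methyl}heptanal (C6 epimers) | CC(O)[C@@H](Br)C[C@H](CO[Si](CC)(CC)CC)[C@](C)(Cl)C=O
F6 | step 9 | (3S,5R,6S,7E)-3,8-dibromo-6-chloro-6-methyl-5-{[(triethylsilyl)oxy]methyl}oct-7-en-2-ol (C2 epimers) | CC(O)[C@@H](Br)C[C@H](CO[Si](CC)(CC)CC)[C@](C)(Cl)/C=C/Br
F7 | step 3 | (1S,4S,7R)-7-bromo-1,5-dimethyl-2-oxabicyclo[2.2.2]oct-5-en-3-one (Br exo) | C[C@]12OC(=O)[C@H](C(C)=C1)C[C@H]2Br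
F8 | step 3 | (1S)-2,4-dimethylcyclohexa-2,4-diene-1-carboxylic acid | OC(=O)[C@H]1CC=C(C)C=C1C
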